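Ring C is disconnected at C3–C4 and O1–C8a, giving a fully substituted 2-fluorobenzoyl chloride (ring A plus C4) and the O1–C2–C3 unit bearing ring B. In the key step a β-oxido alkyllithium from an enantiopure (R)-chlorohydrin is C-acylated, and the lithium aldolate closes ring C by intramolecular SNAr at C8a. The step exploits the ortho relationship of the C4 ketone and C8a on ring A, which activates fluoride displacement, and the fact that C2 lies between the two reacting atoms O1 and C3, so its configuration (from CBS reduction) is carried through untouched. The lavandulyl centre comes from an Evans deconjugative alkylation; ring A is assembled by three directed metalations.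

Key step: step 13

Remark: lithiation of 2 with n-BuLi is assumed to occur at the carbon between the two MOMO groups (coordination control), not next to fluorine.

**Step 1**
Reactants: 1 5-fluorobenzene-1,3-diol
Product: 2 1-fluoro-3,5-bis(methoxymethoxy)benzene
Conditions: MOMCl, i-Pr2NEt, CH2Cl2, 0 °C → rt
Reagents that add atoms: chloromethyl methyl ether, COCCl
Why: O-alkylation of both phenols with the reactive α-chloro ether (Williamson-type) should install MOM groups that direct the later ortho-metalations and can be removed at the end without base.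

**Step 2**
Reactants: 2 1-fluoro-3,5-bis(methoxymethoxy)benzene; 3 1-bromo-3-methylbut-2-ene (prenyl bromide)
Product: 6 5-fluoro-1,3-bis(methoxymethoxy)-2-(3-methylbut-2-en-1-yl)benzene, via aryllithium 4 (not isolated), via arylcopper 5 (not isolated)
Conditions: n-BuLi, THF, −78 → −40 °C; CuI, −78 °C; then 3, −78 → 0 °C
Reagents that add atoms: none
Why: Directed ortho-metalation should take place at the carbon flanked by two MOMO groups, and transmetalation to the organocopper (monovalent copper) should give SN2 coupling at the primary carbon of prenyl bromide without allylic transposition.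

**Step 3**
Reactants: 7 (4S)-4-benzyl-1,3-oxazolidin-2-one; 8 3-methylbut-2-enoyl chloride
Product: 10 (4S)-4-benzyl-3-(3-methylbut-2-enoyl)-1,3-oxazolidin-2-one, via N-lithio oxazolidinone 9 (not isolated)
Conditions: n-BuLi, THF, −78 °C; then 8, −78 → 0 °C
Reagents that add atoms: none
Why: N-acylation of the lithiated oxazolidinone with an acid chloride is the standard entry to Evans imides and at −78 °C should not deconjugate the enoyl group.

**Step 4**
Reactants: 10 (4S)-4-benzyl-3-(3-methylbut-2-enoyl)-1,3-oxazolidin-2-one; 3 1-bromo-3-methylbut-2-ene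
Product: 12 (4S)-4-benzyl-3-[(2S)-5-methyl-2-(prop-1-en-2-yl)hex-4-enoyl]-1,3-oxazolidin-2-one, via sodium dienolate 11 (not isolated)
Conditions: NaN(SiMe3)2, THF, −78 °C; then 3, −78 → −40 °C
Reagents that add atoms: none
Why: In this deconjugative Evans alkylation, γ-deprotonation should give the chelated (Z)-dienolate, which is alkylated at the α-carbon on the face opposite the benzyl group, setting the (S) centre and leaving the isopropenyl group.

**Step 5**
Reactants: 12 (4S)-4-benzyl-3-[(2S)-5-methyl-2-(prop-1-en-2-yl)hex-4-enoyl]-1,3-oxazolidin-2-one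
Product: 13 (2S)-5-methyl-2-(prop-1-en-2-yl)hex-4-en-1-ol ((S)-lavandulol)
Conditions: LiBH4, H2O (1 equiv), Et2O, 0 °C
Reagents that add atoms: none
Why: Reductive cleavage of the imide by hydride attack at the exocyclic carbonyl should release the primary alcohol and the auxiliary under non-basic conditions that do not epimerise or conjugate the β,γ-unsaturated centre.

**Step 6**
Reactants: 13 (2S)-5-methyl-2-(prop-1-en-2-yl)hex-4-en-1-ol
Product: 14 (2S)-5-methyl-2-(prop-1-en-2-yl)hex-4-en-1-yl trifluoromethanesulfonate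
Conditions: Tf2O, pyridine, CH2Cl2, −78 °C; cold pentane, short cold silica pad; used at once
Reagents that add atoms: trifluoromethanesulfonic anhydride, O=S(=O)(OS(=O)(=O)C(F)(F)F)C(F)(F)F
Why: O-sulfonylation at low temperature should give the primary triflate, the only leaving group reactive enough to alkylate an aryllithium at −78 °C, with the stereocentre untouched.

**Step 7**
Reactants: 6 5-fluoro-1,3-bis(methoxymethoxy)-2-(3-methylbut-2-en-1-yl)benzene; 14 (2S)-5-methyl-2-(prop-1-en-2-yl)hex-4-en-1-yl trifluoromethanesulfonate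
Product: 16 1-fluoro-3,5-bis(methoxymethoxy)-4-(3-methylbut-2-en-1-yl)-2-[(2R)-5-methyl-2-(prop-1-en-2-yl)hex-4-en-1-yl]benzene, via aryllithium 15 (not isolated)
Conditions: n-BuLi, THF, −78 °C; then 14 in pentane/THF, −78 → −50 °C
Reagents that add atoms: none
Why: Directed ortho-metalation should occur between F and MOMO (the two such positions of 6 are equivalent by symmetry), and SN2 alkylation by the primary triflate at −78 °C stays below the temperature of LiF loss to the aryne, the stereocentre β to the reacting carbon being carried over (the descriptor changes to R only by priority).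

**Step 8**
Reactants: 16 1-fluoro-3,5-bis(methoxymethoxy)-4-(3-methylbut-2-en-1-yl)-2-[(2R)-5-methyl-2-(prop-1-en-2-yl)hex-4-en-1-yl]benzene
Product: 18 2-fluoro-4,6-bis(methoxymethoxy)-5-(3-methylbut-2-en-1-yl)-3-[(2R)-5-methyl-2-(prop-1-en-2-yl)hex-4-en-1-yl]benzoic acid, via aryllithium 17 (not isolated)
Conditions: n-BuLi, THF, −78 °C; CO2 (gas), −78 → 0 °C; cold dilute HCl to pH 4
Reagents that add atoms: carbon dioxide, O=C=O
Why: The last ring C–H is flanked by F and MOMO and should be lithiated selectively (directed ortho-metalation), and carboxylation of the aryllithium with CO2 gives the acid.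

**Step 9**
Reactants: 18 2-fluoro-4,6-bis(methoxymethoxy)-5-(3-methylbut-2-en-1-yl)-3-[(2R)-5-methyl-2-(prop-1-en-2-yl)hex-4-en-1-yl]benzoic acid
Product: 19 2-fluoro-4,6-bis(methoxymethoxy)-5-(3-methylbut-2-en-1-yl)-3-[(2R)-5-methyl-2-(prop-1-en-2-yl)hex-4-en-1-yl]benzoyl chloride
Conditions: 1-chloro-N,N,2-trimethylprop-1-en-1-amine, CH2Cl2, 0 °C → rt; evaporation; used crude
Reagents that add atoms: 1-chloro-N,N,2-trimethylprop-1-en-1-amine, CC(C)=C(Cl)N(C)C
Why: The α-chloroenamine should convert the hindered acid into its chloride without releasing HCl, which spares the MOM acetals and the trisubstituted olefins.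

**Step 10**
Reactants: 20 benzene-1,3,5-triol (phloroglucinol)
Product: 21 1,3,5-tris(methoxymethoxy)benzene
Conditions: MOMCl, i-Pr2NEt, CH2Cl2, 0 °C → rt
Reagents that add atoms: chloromethyl methyl ether, COCCl
Why: Threefold O-alkylation with the α-chloro ether under amine base should protect all phenols as MOM ethers, which then direct lithiation.

**Step 11**
Reactants: 21 1,3,5-tris(methoxymethoxy)benzene; 22 2-chloro-N-methoxy-N-methylacetamide
Product: 24 2-chloro-1-[2,4,6-tris(methoxymethoxy)phenyl]ethan-1-one, via aryllithium 23 (not isolated)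
Conditions: n-BuLi, THF, 0 °C; then 22, −78 → −20 °C; aq. NH4Cl
Reagents that add atoms: none
Why: Directed ortho-metalation (all three ring positions are equivalent) followed by Weinreb ketone synthesis should stop at the chelated tetrahedral adduct and give the α-chloro ketone on work-up.

**Step 12**
Reactants: 24 2-chloro-1-[2,4,6-tris(methoxymethoxy)phenyl]ethan-1-one
Product: 25 (1R)-2-chloro-1-[2,4,6-tris(methoxymethoxy)phenyl]ethan-1-ol
Conditions: (R)-2-methyl-CBS-oxazaborolidine (cat.), BH3·SMe2, THF, −20 °C; MeOH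
Reagents that add atoms: none
Why: In the CBS reduction the ketone binds the oxazaborolidine boron with the bulky aryl group turned away from the catalyst, and intramolecular hydride delivery to one face should give the (R)-chlorohydrin with the (R)-catalyst.

**Step 13**
Reactants: 25 (1R)-2-chloro-1-[2,4,6-tris(methoxymethoxy)phenyl]ethan-1-ol; 19 2-fluoro-4,6-bis(methoxymethoxy)-5-(3-methylbut-2-en-1-yl)-3-[(2R)-5-methyl-2-(prop-1-en-2-yl)hex-4-en-1-yl]benzoyl chloride
Product: 29 (2S)-5,7-bis(methoxymethoxy)-6-(3-methylbut-2-en-1-yl)-8-[(2R)-5-methyl-2-(prop-1-en-2-yl)hex-4-en-1-yl]-2-[2,4,6-tris(methoxymethoxy)phenyl]-2,3-dihydro-4H-chromen-4-one, via lithium alkoxide 26 (not isolated), via dilithio species 27 (not isolated), via lithium aldolate 28 (not isolated)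
Conditions: 25: n-BuLi, THF, −78 °C; LiC10H8 (lithium naphthalenide, 2 equiv), −78 °C; slow cannulation into 19 in THF, −78 °C; then −78 → 20 °C; pH 7 buffer
Reagents that add atoms: none
Why: The C–Li bond of the β-oxido alkyllithium 27 is far more nucleophilic than its O–Li bond, so slow addition to acid chloride 19 at −78 °C should give the ketone by C-acylation (bond C3–C4) without O-acylation, and the doubly ortho-substituted ketone resists a second addition. The lithium aldolate 28 then attacks C8a, where fluoride sits ortho to the new C4 carbonyl, in an addition–elimination SNAr through a Meisenheimer intermediate that forms O1–C8a and closes ring C as a six-membered ring (6-exo-trig attack on the arene carbon), the forming ring holding the carbonyl in the plane of ring A where it stabilises the negative charge. The closest known reaction types are ketone synthesis from an organolithium and an acid chloride and the chromanone-forming intramolecular SNAr of 2-fluoroaryl β-hydroxy ketones, telescoped here from a chlorohydrin-derived β-oxido alkyllithium. No stereocentre is created: C2 is carried over from 25 with its configuration intact because the two new bonds are made at its neighbours O1 and C3. The step needs ring closure to outrun retro-aldol cleavage and dehydration of 28, which the absence of any free base after acylation, the low temperature and the good nucleofuge fluoride should secure (both MOMO groups of ring A are meta to C8a and do not deactivate it). Fluoride is the only leaving group activated by the ketone, so the MOM ethers should not be displaced.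

**Step 14**
Reactants: 29 (2S)-5,7-bis(methoxymethoxy)-6-(3-methylbut-2-en-1-yl)-8-[(2R)-5-methyl-2-(prop-1-en-2-yl)hex-4-en-1-yl]-2-[2,4,6-tris(methoxymethoxy)phenyl]-2,3-dihydro-4H-chromen-4-one
Product: 31 (2S)-5,7-dihydroxy-6-(3-methylbut-2-en-1-yl)-8-[(2R)-5-methyl-2-(prop-1-en-2-yl)hex-4-en-1-yl]-2-(2,4,6-trihydroxyphenyl)-2,3-dihydro-4H-chromen-4-one, via pentakis(trimethylsilyl) ether 30 (not isolated)
Conditions: Me3SiOTf, 2,2'-bipyridyl, CH2Cl2, 0 °C → rt; then H2O, rt
Reagents that add atoms: none
Why: Me3SiOTf–2,2'-bipyridyl should convert the aryl MOM ethers into aryl trimethylsilyl ethers through N-(methoxymethyl)pyridinium salts under buffered, non-protic conditions, and water then frees the phenols without ionising the C2–O1 bond or touching the olefins.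

**Compound list**

1 | 5-fluorobenzene-1,3-diol | Oc1cc(O)cc(F)c1 | starting material
2 | 1-fluoro-3,5-bis(methoxymethoxy)benzene | COCOc1cc(F)cc(OCOC)c1 | intermediate
3 | 1-bromo-3-methylbut-2-ene (prenyl bromide) | CC(C)=CCBr | starting material
4 | [4-fluoro-2,6-bis(methoxymethoxy)phenyl]lithium | [Li]c1c(OCOC)cc(F)cc1OCOC | intermediate
5 | [4-fluoro-2,6-bis(methoxymethoxy)phenyl]copper | [Cu]c1c(OCOC)cc(F)cc1OCOC | intermediate
6 | 5-fluoro-1,3-bis(methoxymethoxy)-2-(3-methylbut-2-en-1-yl)benzene | COCOc1cc(F)cc(OCOC)c1CC=C(C)C | intermediate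
7 | (4S)-4-benzyl-1,3-oxazolidin-2-one | O=C1N[C@@H](Cc2ccccc2)CO1 | starting material
8 | 3-methylbut-2-enoyl chloride | CC(C)=CC(=O)Cl | starting material
9 | N-lithio derivative of 7 | [Li]N1[C@@H](Cc2ccccc2)COC1=O | intermediate
10 | (4S)-4-benzyl-3-(3-methylbut-2-enoyl)-1,3-oxazolidin-2-one | CC(C)=CC(=O)N1[C@@H](Cc2ccccc2)COC1=O | intermediate
11 | sodium (Z)-dienolate of 10 | C=C(C)/C=C(\O[Na])N1[C@@H](Cc2ccccc2)COC1=O | intermediate
12 | (4S)-4-benzyl-3-[(2S)-5-methyl-2-(prop-1-en-2-yl)hex-4-enoyl]-1,3-oxazolidin-2-one | C=C(C)[C@H](CC=C(C)C)C(=O)N1[C@@H](Cc2ccccc2)COC1=O | intermediate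
13 | (2S)-5-methyl-2-(prop-1-en-2-yl)hex-4-en-1-ol ((S)-lavandulol) | C=C(C)[C@H](CC=C(C)C)CO | intermediate
14 | (2S)-5-methyl-2-(prop-1-en-2-yl)hex-4-en-1-yl trifluoromethanesulfonate | C=C(C)[C@H](CC=C(C)C)COS(=O)(=O)C(F)(F)F | intermediate
15 | [6-fluoro-2,4-bis(methoxymethoxy)-3-(3-methylbut-2-en-1-yl)phenyl]lithium | COCOc1c([Li])c(F)cc(OCOC)c1CC=C(C)C | intermediate
16 | 1-fluoro-3,5-bis(methoxymethoxy)-4-(3-methylbut-2-en-1-yl)-2-[(2R)-5-methyl-2-(prop-1-en-2-yl)hex-4-en-1-yl]benzene | C=C(C)[C@H](CC=C(C)C)Cc1c(OCOC)c(CC=C(C)C)c(OCOC)cc1F | intermediate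
17 | aryllithium from 16 (lithiated at the ring carbon between F and MOMO) | C=C(C)[C@H](CC=C(C)C)Cc1c(OCOC)c(CC=C(C)C)c(OCOC)c([Li])c1F | intermediate
18 | 2-fluoro-4,6-bis(methoxymethoxy)-5-(3-methylbut-2-en-1-yl)-3-[(2R)-5-methyl-2-(prop-1-en-2-yl)hex-4-en-1-yl]benzoic acid | C=C(C)[C@H](CC=C(C)C)Cc1c(OCOC)c(CC=C(C)C)c(OCOC)c(C(=O)O)c1F | intermediate
19 | 2-fluoro-4,6-bis(methoxymethoxy)-5-(3-methylbut-2-en-1-yl)-3-[(2R)-5-methyl-2-(prop-1-en-2-yl)hex-4-en-1-yl]benzoyl chloride | C=C(C)[C@H](CC=C(C)C)Cc1c(OCOC)c(CC=C(C)C)c(OCOC)c(C(=O)Cl)c1F | intermediate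
20 | benzene-1,3,5-triol (phloroglucinol) | Oc1cc(O)cc(O)c1 | starting material
21 | 1,3,5-tris(methoxymethoxy)benzene | COCOc1cc(OCOC)cc(OCOC)c1 | intermediate
22 | 2-chloro-N-methoxy-N-methylacetamide | CON(C)C(=O)CCl | starting material
23 | [2,4,6-tris(methoxymethoxy)phenyl]lithium | [Li]c1c(OCOC)cc(OCOC)cc1OCOC | intermediate
24 | 2-chloro-1-[2,4,6-tris(methoxymethoxy)phenyl]ethan-1-one | O=C(CCl)c1c(OCOC)cc(OCOC)cc1OCOC | intermediate
25 | (1R)-2-chloro-1-[2,4,6-tris(methoxymethoxy)phenyl]ethan-1-ol | O[C@H](c1c(OCOC)cc(OCOC)cc1OCOC)CCl | intermediate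
26 | lithium alkoxide of 25 | [Li]O[C@H](c1c(OCOC)cc(OCOC)cc1OCOC)CCl | intermediate
27 | O,C-dilithio species from 25 (β-oxido alkyllithium, carbinol configuration unchanged) | [Li]O[C@H](c1c(OCOC)cc(OCOC)cc1OCOC)C[Li] | intermediate
28 | lithium aldolate: lithium (1S)-3-oxo-3-aryl-1-[2,4,6-tris(methoxymethoxy)phenyl]propan-1-olate, aryl being the 2-fluoro ring A of 19 | C=C(C)[C@H](CC=C(C)C)Cc1c(OCOC)c(CC=C(C)C)c(OCOC)c(C(=O)C[C@H](O[Li])c2c(OCOC)cc(OCOC)cc2OCOC)c1F | intermediate
29 | (2S)-5,7-bis(methoxymethoxy)-6-(3-methylbut-2-en-1-yl)-8-[(2R)-5-methyl-2-(prop-1-en-2-yl)hex-4-en-1-yl]-2-[2,4,6-tris(methoxymethoxy)phenyl]-2,3-dihydro-4H-chromen-4-one | C=C(C)[C@H](CC=C(C)C)Cc1c(OCOC)c(CC=C(C)C)c(OCOC)c2c1O[C@H](c1c(OCOC)cc(OCOC)cc1OCOC)CC2=O | intermediate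
30 | pentakis(trimethylsilyl) ether of 31 | C=C(C)[C@H](CC=C(C)C)Cc1c(O[Si](C)(C)C)c(CC=C(C)C)c(O[Si](C)(C)C)c2c1O[C@H](c1c(O[Si](C)(C)C)cc(O[Si](C)(C)C)cc1O[Si](C)(C)C)CC2=O | intermediate
31 | (2S)-5,7-dihydroxy-6-(3-methylbut-2-en-1-yl)-8-[(2R)-5-methyl-2-(prop-1-en-2-yl)hex-4-en-1-yl]-2-(2,4,6-trihydroxyphenyl)-2,3-dihydro-4H-chromen-4-one | C=C(C)[C@H](CC=C(C)C)Cc1c(O)c(CC=C(C)C)c(O)c2c1O[C@H](c1c(O)cc(O)cc1O)CC2=O | target

**Step count and risks**

Total step count: 14. Longest linear sequence: 9 steps (steps 3, 4, 5, 6, 7, 8, 9, 13, 14).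

Steps most likely to fail:

1. Step 13. The lithium aldolate 28 may undergo retro-aldol cleavage or dehydration before the SNAr ring closure, which would erode the C2 configuration. The dianion may also add twice to the ketone or enolise it during acylation. The fallback sets out from 19 and comes back at 29. The acid chloride would be converted (MeNHOMe·HCl, pyridine, CH2Cl2) into the N-methoxy-N-methylamide F1. Its chelated adduct with dilithio species 27 cannot over-add or enolise, and a cold quench would give the isolated β-hydroxy ketone F2. F2 would then be cyclised in a separate SNAr step under mild carbonate conditions (Cs2CO3, MeCN, rt) to give 29.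

2. Step 7. The β-branched homoallylic triflate 14 may ionise or eliminate, and the ortho-fluoro aryllithium 15 may lose LiF to the aryne, before the C–C bond forms. The fallback sets out from 6 and 13 and comes back at 16. Aryllithium 15 would be quenched with I2 to give 1-fluoro-2-iodo-3,5-bis(methoxymethoxy)-4-(3-methylbut-2-en-1-yl)benzene F3. Alcohol 13 would be converted (I2, PPh3, imidazole) into (2S)-1-iodo-5-methyl-2-(prop-1-en-2-yl)hex-4-ene F4, and Zn insertion (Zn, LiCl, THF) would give [(2S)-5-methyl-2-(prop-1-en-2-yl)hex-4-en-1-yl]zinc iodide F5. Negishi coupling of F3 with F5 (Pd(OAc)2, 2-dicyclohexylphosphino-2',6'-dimethoxybiphenyl, THF, rt) would give 16.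

3. Step 14. The C2–O1 bond next to the trioxygenated ring B may ionise under Lewis-acidic conditions, causing epimerisation at C2 or ring opening, and the prenyl or lavandulyl olefins may cyclise onto the freed phenols. The fallback sets out from 29 and comes back at 31. The MOM groups would be removed by plain acidic methanolysis (HCl, MeOH, rt) without trying to hold C2. Because the lavandulyl centre is fixed, 31 and its (2R)-epimer F6 are diastereomers and would be separated by preparative reversed-phase HPLC. F6 would be re-equilibrated under the same acidic conditions and recycled.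

**Further compounds**

F1 | step 13 | 2-fluoro-N-methoxy-4,6-bis(methoxymethoxy)-N-methyl-5-(3-methylbut-2-en-1-yl)-3-[(2R)-5-methyl-2-(prop-1-en-2-yl)hex-4-en-1-yl]benzamide | C=C(C)[C@H](CC=C(C)C)Cc1c(OCOC)c(CC=C(C)C)c(OCOC)c(C(=O)N(C)OC)c1F
F2 | step 13 | (3S)-1-{2-fluoro-4,6-bis(methoxymethoxy)-5-(3-methylbut-2-en-1-yl)-3-[(2R)-5-methyl-2-(prop-1-en-2-yl)hex-4-en-1-yl]phenyl}-3-hydroxy-3-[2,4,6-tris(methoxymethoxy)phenyl]propan-1-one | C=C(C)[C@H](CC=C(C)C)Cc1c(OCOC)c(CC=C(C)C)c(OCOC)c(C(=O)C[C@H](O)c2c(OCOC)cc(OCOC)cc2OCOC)c1F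
F3 | step 7 | 1-fluoro-2-iodo-3,5-bis(methoxymethoxy)-4-(3-methylbut-2-en-1-yl)benzene | COCOc1c(I)c(F)cc(OCOC)c1CC=C(C)C
F4 | step 7 | (2S)-1-iodo-5-methyl-2-(prop-1-en-2-yl)hex-4-ene | C=C(C)[C@H](CC=C(C)C)CI
F5 | step 7 | [(2S)-5-methyl-2-(prop-1-en-2-yl)hex-4-en-1-yl]zinc iodide | C=C(C)[C@H](CC=C(C)C)C[Zn]I
F6 | step 14 | (2R)-5,7-dihydroxy-6-(3-methylbut-2-en-1-yl)-8-[(2R)-5-methyl-2-(prop-1-en-2-yl)hex-4-en-1-yl]-2-(2,4,6-trihydroxyphenyl)-2,3-dihydro-4H-chromen-4-one | C=C(C)[C@H](CC=C(C)C)Cc1c(O)c(CC=C(C)C)c(O)c2c1O[C@@H](c1c(O)cc(O)cc1O)CC2=O
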